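**Compound numbering used throughout** (names and SMILES are in the list after the steps)

1 (R)-pent-4-yn-2-ol; 2 benzoyl chloride; 3 alkynyl benzoate; 4 trichloroacetyl chloride; 5 dichloroketene; 6 dichlorocyclobutenone; 7 cyclobutenone; 8 ethoxyacetylene; 9 vinylketene; 10 vinylcyclobutenone; 11 dienylketene; 12 cyclohexadienone; 13 ring A phenol; 14 resorcinol benzoate; 15 benzyl bromide; 16 bis(benzyl ether) benzoate; 17 arylpropanol; 18 methyl (R)-3-hydroxybutanoate; 19 benzyl trichloroacetimidate; 20 benzyl ether ester; 21 unit D acid; 22 ester of 17 with 21; 23 aldehyde; 24 ring C acid; 25 ethyl (S)-3-hydroxybutanoate; 26 allyl alcohol; 27 allyl (S)-3-hydroxybutanoate; 28 allyl ester of units B–C–D; 29 acid of units B–C–D; 30 pentabenzyl ether of the target; 31 Hansforester J.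

## Analysis of the target

Hansforester J is an open-chain tetramer of four hydroxy-acid-type units joined head to tail by three ester bonds. Unit A is a 1-arylpropan-2-ol whose arene (ring A) is a resorcinol, unit B is a 3-hydroxybutanoate, unit C is a 2,4-dihydroxybenzoate (ring C) carrying a 2-hydroxypropyl chain at C6, and unit D is a terminal 3-hydroxybutanoate with a free hydroxyl. There are four stereocentres, all secondary methyl carbinols and all (R), and because ester links separate them none can control another, so each must be brought in enantiopure. The sensitive groups are the β-aroyloxy ester of unit B, which loses carboxylate by E1cB elimination once its α-position is acidified, the β-hydroxy ester of unit D, and the free resorcinols. The ring C carboxyl is flanked by two ortho substituents, which makes it a poor acyl donor, and a free carbinol on its side chain would close onto it as a six-membered lactone. With ring A numbered so that the hydroxyls sit on C1 and C3, the carbon chain sits on C5, meta to both oxygens, a position that electrophilic substitution of a resorcinol does not reach. The strategy rests on building ring A from a four-carbon vinylketene (C1, C4, C5, C6) and a two-carbon ynol ether (C2, C3), which places oxygen on C1 and C3 and the chain on C5 by construction. Ring C is the same arene with one extra carbon on C6 (equivalent to C4), so the benzannulation product serves both arenes.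

## Retrosynthetic reasoning

**31 to 30.** All five hydroxyls that are free in the target (four phenols and the unit D carbinol) are carried as benzyl ethers, so the last step is a neutral hydrogenolysis. None of the three ester C–O bonds is benzylic, so they survive it. This choice fixes benzyl as the protecting group for everything upstream.

**30 to 29 and 17.** The acyl–oxygen bond between the unit B carbonyl and the ring A carbinol is cut. This is the most convergent cut: an alcohol with one stereocentre and an acid with three. It is also an ordinary aliphatic ester, formed with retention at the carbinol of 17. The forward step has to activate a β-aroyloxy acid without triggering β-elimination.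

**29 to 28, then to 24 and 27.** The hindered aryl ester is cut at the alkyl C–O bond of unit B, not at the acyl–oxygen bond. In the forward direction the carboxylate of 24 acts as the nucleophile in a Mitsunobu reaction on the (S)-alcohol 27, and inversion gives the (R) centre. The carboxyl of 24 is therefore never made electrophilic, so the ester oxygen on its own side chain cannot close the lactone. The allyl ester of 27 is chosen because it can be removed under neutral conditions in the presence of benzyl ethers; 27 comes from 25 and 26 by transesterification.

**24 to 23, to 22, then to 17 and 21.** The aryl–carboxyl bond of ring C is cut. Going forward, 22 is formylated at C6 and the aldehyde 23 is oxidised. C6 is ortho to one benzyloxy group and para to the other, and it is less hindered than C2, which lies between the two benzyloxy groups. The carbinol of 17 is esterified with 21 before the formyl carbon is introduced, so a free side-chain hydroxyl and a carboxyl never coexist on ring C. Acid 21 comes from 18 by acid-catalysed benzylation with 19 (giving 20) and hydrolysis.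

**17 to 16, to 14, to 13.** These are protecting-group changes: the ethyl ether of 13 is cleaved, both phenols of 14 are benzylated with two molecules of 15, and the benzoate of 16 is removed. The carbinol is carried as a benzoate, not a silyl ether, because Lewis-acid dealkylation with a boron halide converts secondary silyl ethers into bromides, which would destroy the stereocentre.

**13 to 7 and 8.** This is the key disconnection. Ring bonds C1–C2 and C3–C4 are cut, returning the four-carbon cyclobutenone 7 and the two-carbon ynol ether 8. No other disconnection of ring A gives the 1,3,5 pattern directly from an acyclic chiral-pool carbinol. The forward reaction must join the ketene carbon to the CH end of 8 and leave the remote (R)-carbinol untouched.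

**7 to 6, then to 3 and 5; 3 to 1 and 2.** The cyclobutenone comes from [2+2] cycloaddition of dichloroketene 5 (made in the flask from 4) to the terminal alkyne of 3, followed by reductive removal of both chlorines. Benzoate 3 comes from the commercial alcohol 1 and 2, so the ring A and ring C stereocentres are both bought.

## Alternatives that were turned down

Alternative 1: double Baeyer–Villiger oxidation.
- Disconnection: the two C–O bonds between the arylpropan-2-yl carbons and their ester oxygens. The precursor is the bis-ketone A2, in which both of these linkages are α-methyl ketones.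
- Forward key step: a buffered peroxy acid inserts oxygen twice, with migration of the secondary carbon and retention, to give the pentakis(benzyl carbonate) A1.
- For it: two ester bonds form in one operation without any carboxyl activation, so the β-elimination risk that steps 14 and 16 of the chosen route carry is absent here. Migratory aptitude favours the secondary carbon over the inductively deactivated CH2.
- Against it: the two (R) carbinols become two epimerisable α-methyl ketone centres that would have to be made by asymmetric C–C bond formation, whereas the chiral pool supplies the carbinols directly. Each ketone is also a β-acyloxy ketone and prone to elimination. The resorcinol rings need deactivating carbonate groups to survive the peracid. A2 is as complex as the target and still needs both 1,3,5-substituted arenes.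
- Comparison: longer and riskier. The chosen strategy gives up the one-pot formation of two esters and in return uses separately testable esterifications and purchased stereocentres.

Alternative 2: carboxylate-directed C–H alkylation with an epoxide.
- Disconnection: the aryl C6–CH2 bond of ring C and the lactone C–O bond.
- Forward key step: Pd(OAc)2 with an N-acyl amino acid ligand brings about ortho palladation of 2,4-bis(benzyloxy)benzoic acid A4, the aryl–palladium bond opens (R)-2-methyloxirane A5 at its CH2, and lactonisation gives the isochromanone A3 with the stereocentre untouched.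
- For it: one step from two cheap compounds to the whole ring C skeleton. Ring A could follow by lactone opening and decarboxylation. On step count to the arylpropanol it is clearly better than the seven steps to 17.
- Against it: A3 is the lactone, the thermodynamic sink of ring C. It must be opened and its carbinol acylated while the carboxylate is kept from reclosing, and every later activation of that carboxyl has the δ-oxygen nearby. For ring A the directing carboxyl is installed only to be removed.
- Comparison: the chosen strategy is longer. In exchange, ring C never passes through a lactone, because its carbinol is acylated before the carboxyl carbon exists. Ring A carries no vestigial directing group, and the ring-forming step needs no metal catalyst or ligand tuning.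

Alternative 3: carbonylative ring opening of an epoxide.
- Disconnection: the C1–C2 bond of unit B and its ester C–O bond.
- Forward key step: under Co2(CO)8 with a hydroxypyridine co-catalyst, the cobalt carbonyl anion opens epoxide A5 at its CH2, carbonyl insertion gives an acylcobalt species, and alcohol 17 intercepts it to give the hydroxy ester A6 with the new 3-hydroxyl free.
- For it: unit B is made with no protecting group and no carboxyl activation. All four stereocentres could be traced to A5. On atom economy it is better than the chosen route.
- Against it: the carbonylation is normally run in a simple alcohol as solvent. Here a valuable secondary alcohol would be the limiting reagent, so slow alcoholysis of the acylcobalt species lets β-lactone formation and oligomerisation compete. A6 has the (R) hydroxyl, which would then have to be acylated with retention by the hindered acid 24, the esterification that the chosen route avoids. The step also does nothing for the arenes.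
- Comparison: it solves a problem that commercial 3-hydroxybutanoates already solve and adds pressure equipment. The chosen strategy places its one unusual step early, on simple material, and forms the ester units by standard reactions.

Key step: step 4

Assumption: the target is read as (R) at all four carbinol carbons, and ethoxyacetylene is used as its commercial solution in hexanes.

## Route

Step 1
Reactants: 1 (R)-pent-4-yn-2-ol; 2 benzoyl chloride
Product: 3 (2R)-pent-4-yn-2-yl benzoate
Conditions: pyridine, DMAP (cat.), CH2Cl2, 0 °C → rt
Reagents that add atoms: none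
Why: DMAP-catalysed acylation of a secondary alcohol; the C–O bond of the stereocentre is not touched. The benzoate is inert to ketenes and zinc and, unlike a silyl ether, is not converted into a bromide by the boron halide of step 5.

Step 2
Reactants: 3 (2R)-pent-4-yn-2-yl benzoate; 4 trichloroacetyl chloride
Product: 6 (2R)-1-(4,4-dichloro-3-oxocyclobut-1-en-1-yl)propan-2-yl benzoate, via dichloroketene 5 (not isolated)
Conditions: Zn–Cu couple, Et2O/DME, slow addition of 4, rt
Reagents that add atoms: none
Why: Zinc dechlorinates 4 to dichloroketene, which adds to the terminal alkyne in a [2+2] cycloaddition; the ketene carbonyl carbon bonds to the terminal CH, so the chain ends up on C3 of the cyclobutenone. Any 2,4-dichloro isomer formed by chlorine shift converges on the same product in step 3.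

Step 3
Reactants: 6 (2R)-1-(4,4-dichloro-3-oxocyclobut-1-en-1-yl)propan-2-yl benzoate
Product: 7 (2R)-1-(3-oxocyclobut-1-en-1-yl)propan-2-yl benzoate
Conditions: Zn dust, AcOH, TMEDA, EtOH, 0 °C → rt
Reagents that add atoms: none
Why: Reductive dechlorination of the α-chloro ketone by zinc with acetic acid as proton source; the amine–acid buffer keeps the medium too weakly basic for vinylogous elimination of the benzoate.

Step 4
Reactants: 7 (2R)-1-(3-oxocyclobut-1-en-1-yl)propan-2-yl benzoate; 8 ethoxyacetylene
Product: 13 (2R)-1-(3-ethoxy-5-hydroxyphenyl)propan-2-yl benzoate, via vinylketene 9 (not isolated), via vinylcyclobutenone 10 (not isolated), via dienylketene 11 (not isolated), via cyclohexadienone 12 (not isolated)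
Conditions: 8 (2 equiv), toluene, sealed tube, 80 °C
Reagents that add atoms: none
Why: This is the Danheiser benzannulation, a known cascade of four pericyclic events for cyclobutenones and ynol ethers. At 80 °C 7 opens by a 4π electrocyclic reaction to vinylketene 9, and a [2+2] cycloaddition then joins the electrophilic ketene carbon (future C1) to the nucleophilic CH end of 8 (C2) and the ketene α-carbon (C4) to the ethoxy-bearing carbon (C3), giving 10. Strained 10 reopens (4π) to dienylketene 11, and ring A closes between the ketene carbon C1 and the terminal methylene C6 by a thermal disrotatory 6π electrocyclisation to 12, whose tautomerisation to the phenol makes the sequence irreversible. The net result is two new σ-bonds, C1–C2 and C3–C4, with hydroxyl on C1, ethoxy on C3 and the chain on C5. The only selectivity needed is the orientation of the [2+2] step, and the oxygen lone pair of 8 secures it by making the CH carbon the nucleophilic end; the same polarisation makes 8 a better ketene trap than 7 or 9. The isomer of 11 that cannot cyclise can return to 10 and pass through the productive isomer. No stereocentre is created, because the sp3 ring carbon of 10 is lost on ring opening, and the (R)-carbinol lies one CH2 outside the reacting array and sees only neutral heat.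

Step 5
Reactants: 13 (2R)-1-(3-ethoxy-5-hydroxyphenyl)propan-2-yl benzoate
Product: 14 (2R)-1-(3,5-dihydroxyphenyl)propan-2-yl benzoate
Conditions: BBr3 (3 equiv), CH2Cl2, −78 → 0 °C; then H2O
Reagents that add atoms: none
Why: Lewis-acid cleavage of an aryl alkyl ether: boron binds the ether oxygen and bromide attacks the primary ethyl carbon. The secondary benzoate is a much poorer site for bromide attack at this temperature, so the carbinol C–O bond stays intact.

Step 6
Reactants: 14 (2R)-1-(3,5-dihydroxyphenyl)propan-2-yl benzoate; 15 benzyl bromide (two equivalents, one for each phenol)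
Product: 16 (2R)-1-[3,5-bis(benzyloxy)phenyl]propan-2-yl benzoate
Conditions: 15 (2.2 equiv), K2CO3 (3 equiv), DMF, rt
Reagents that add atoms: benzyl bromide (the second equivalent of 15), BrCc1ccccc1
Why: Double Williamson etherification: each of the two phenoxides displaces bromide from one molecule of 15, so two molecules of 15 are consumed and both benzyl groups of 16 come from it. The carbonate base deprotonates only the phenols and leaves the benzoate alone.

Step 7
Reactants: 16 (2R)-1-[3,5-bis(benzyloxy)phenyl]propan-2-yl benzoate
Product: 17 (2R)-1-[3,5-bis(benzyloxy)phenyl]propan-2-ol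
Conditions: NaOH, MeOH/THF/H2O, 40 °C; then dilute HCl
Reagents that add atoms: none
Why: Saponification by acyl–oxygen cleavage, so the carbinol keeps its (R) configuration; aryl benzyl ethers are stable to hydroxide.

Step 8
Reactants: 18 methyl (R)-3-hydroxybutanoate; 19 benzyl 2,2,2-trichloroacetimidate
Product: 20 methyl (3R)-3-(benzyloxy)butanoate
Conditions: TfOH (cat.), cyclohexane/CH2Cl2, rt
Reagents that add atoms: none
Why: Acid-catalysed O-benzylation with the imidate; the absence of base avoids retro-aldol and E1cB pathways of the β-hydroxy ester, and the stereocentre's C–O bond is not broken.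

Step 9
Reactants: 20 methyl (3R)-3-(benzyloxy)butanoate
Product: 21 (3R)-3-(benzyloxy)butanoic acid
Conditions: LiOH, THF/H2O, 0 °C → rt; then dilute HCl
Reagents that add atoms: lithium hydroxide, [Li+].[OH-]
Why: Ester saponification at low temperature; benzyloxide is a poor leaving group, so β-elimination should not compete.

Step 10
Reactants: 17 (2R)-1-[3,5-bis(benzyloxy)phenyl]propan-2-ol; 21 (3R)-3-(benzyloxy)butanoic acid
Product: 22 (2R)-1-[3,5-bis(benzyloxy)phenyl]propan-2-yl (3R)-3-(benzyloxy)butanoate
Conditions: EDC·HCl, DMAP (cat.), CH2Cl2, 0 °C → rt
Reagents that add atoms: none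
Why: Steglich esterification with retention at both carbinols. Acylating the side-chain hydroxyl at this point means ring C never carries a free carbinol next to its carboxyl.

Step 11
Reactants: 22 (2R)-1-[3,5-bis(benzyloxy)phenyl]propan-2-yl (3R)-3-(benzyloxy)butanoate
Product: 23 (2R)-1-[3,5-bis(benzyloxy)-2-formylphenyl]propan-2-yl (3R)-3-(benzyloxy)butanoate
Conditions: POCl3, DMF, 0 → 60 °C; then aq NaOAc
Reagents that add atoms: N,N-dimethylformamide, CN(C)C=O; water, O
Why: Vilsmeier–Haack formylation of the only electron-rich ring. The chloroiminium ion attacks the carbon ortho to the chain, which is para to one benzyloxy group and ortho to the other, in preference to the crowded carbon between the two benzyloxy groups; the first formyl group deactivates the ring against a second.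

Step 12
Reactants: 23 (2R)-1-[3,5-bis(benzyloxy)-2-formylphenyl]propan-2-yl (3R)-3-(benzyloxy)butanoate
Product: 24 2,4-bis(benzyloxy)-6-[(2R)-2-{[(3R)-3-(benzyloxy)butanoyl]oxy}propyl]benzoic acid
Conditions: NaClO2, NaH2PO4, 2-methylbut-2-ene, t-BuOH/H2O, rt
Reagents that add atoms: sodium chlorite, [Na+].[O-]Cl=O
Why: Pinnick oxidation of the aldehyde; the alkene scavenger removes hypochlorous acid before it can chlorinate the electron-rich ring.

Step 13
Reactants: 25 ethyl (S)-3-hydroxybutanoate; 26 prop-2-en-1-ol
Product: 27 prop-2-en-1-yl (3S)-3-hydroxybutanoate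
Conditions: Ti(OiPr)4 (cat.), 26 as solvent, reflux
Reagents that add atoms: none
Why: Titanate-catalysed transesterification under neutral conditions, driven by excess allyl alcohol; the stereocentre is not involved.

Step 14
Reactants: 24 2,4-bis(benzyloxy)-6-[(2R)-2-{[(3R)-3-(benzyloxy)butanoyl]oxy}propyl]benzoic acid; 27 prop-2-en-1-yl (3S)-3-hydroxybutanoate
Product: 28 prop-2-en-1-yl (3R)-3-({2,4-bis(benzyloxy)-6-[(2R)-2-{[(3R)-3-(benzyloxy)butanoyl]oxy}propyl]benzoyl}oxy)butanoate
Conditions: PPh3, DIAD, toluene, 0 °C → rt
Reagents that add atoms: none
Why: Mitsunobu esterification: the carboxylate of 24 displaces the oxyphosphonium of 27 by SN2, so the (S)-alcohol becomes the (R)-ester by inversion. The hindered carboxyl acts only as a nucleophile, which avoids both its low reactivity as an acyl donor and lactonisation onto the side-chain ester oxygen.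

Step 15
Reactants: 28 prop-2-en-1-yl (3R)-3-({2,4-bis(benzyloxy)-6-[(2R)-2-{[(3R)-3-(benzyloxy)butanoyl]oxy}propyl]benzoyl}oxy)butanoate
Product: 29 (3R)-3-({2,4-bis(benzyloxy)-6-[(2R)-2-{[(3R)-3-(benzyloxy)butanoyl]oxy}propyl]benzoyl}oxy)butanoic acid
Conditions: Pd(PPh3)4 (cat.), morpholine, THF, rt; then dilute aqueous acid
Reagents that add atoms: none
Why: Tsuji–Trost deallylation: zerovalent palladium ionises the allyl ester to a π-allyl complex, which morpholine captures. The conditions are near neutral, so the benzyl ethers, the three other esters and the β-aroyloxy motif are not affected.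

Step 16
Reactants: 29 (3R)-3-({2,4-bis(benzyloxy)-6-[(2R)-2-{[(3R)-3-(benzyloxy)butanoyl]oxy}propyl]benzoyl}oxy)butanoic acid; 17 (2R)-1-[3,5-bis(benzyloxy)phenyl]propan-2-ol
Product: 30 (2R)-1-[3,5-bis(benzyloxy)phenyl]propan-2-yl (3R)-3-({2,4-bis(benzyloxy)-6-[(2R)-2-{[(3R)-3-(benzyloxy)butanoyl]oxy}propyl]benzoyl}oxy)butanoate
Conditions: EDC·HCl, DMAP (cat.), CH2Cl2, −10 → 0 °C
Reagents that add atoms: none
Why: Steglich esterification of an unhindered aliphatic acid with a secondary alcohol, with retention at every stereocentre; low temperature and only catalytic DMAP are used to keep β-elimination of the aroyloxy group slow.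

Step 17
Reactants: 30 (2R)-1-[3,5-bis(benzyloxy)phenyl]propan-2-yl (3R)-3-({2,4-bis(benzyloxy)-6-[(2R)-2-{[(3R)-3-(benzyloxy)butanoyl]oxy}propyl]benzoyl}oxy)butanoate
Product: 31 Hansforester J
Conditions: H2 (1 atm), Pd/C, EtOAc, rt
Reagents that add atoms: none
Why: Hydrogenolysis of the four aryl benzyl ethers and the one alkyl benzyl ether; the three ester C–O bonds are on non-benzylic carbons and are not cleaved, and no stereocentre is touched.

## Compound list

1 | (R)-pent-4-yn-2-ol | C#CC[C@@H](C)O | starting material
2 | benzoyl chloride | O=C(Cl)c1ccccc1 | starting material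
3 | (2R)-pent-4-yn-2-yl benzoate | C#CC[C@@H](C)OC(=O)c1ccccc1 | intermediate
4 | trichloroacetyl chloride | O=C(Cl)C(Cl)(Cl)Cl | starting material
5 | dichloroketene | O=C=C(Cl)Cl | intermediate
6 | (2R)-1-(4,4-dichloro-3-oxocyclobut-1-en-1-yl)propan-2-yl benzoate | O=C1C=C(C[C@@H](C)OC(=O)c2ccccc2)C1(Cl)Cl | intermediate
7 | (2R)-1-(3-oxocyclobut-1-en-1-yl)propan-2-yl benzoate | O=C1C=C(C[C@@H](C)OC(=O)c2ccccc2)C1 | intermediate
8 | ethoxyacetylene | CCOC#C | starting material
9 | (2R)-4-methylidene-6-oxohex-5-en-2-yl benzoate (vinylketene) | O=C=CC(=C)C[C@@H](C)OC(=O)c1ccccc1 | intermediate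
10 | (2R)-4-(2-ethoxy-4-oxocyclobut-2-en-1-yl)pent-4-en-2-yl benzoate (both epimers at the ring CH) | O=C1C=C(OCC)C1C(=C)C[C@@H](C)OC(=O)c2ccccc2 | intermediate
11 | (2R,5E)-6-ethoxy-4-methylidene-8-oxoocta-5,7-dien-2-yl benzoate (dienylketene) | O=C=C/C(OCC)=C\C(=C)C[C@@H](C)OC(=O)c1ccccc1 | intermediate
12 | (2R)-1-(3-ethoxy-5-oxocyclohexa-1,3-dien-1-yl)propan-2-yl benzoate | O=C1C=C(OCC)C=C(C[C@@H](C)OC(=O)c2ccccc2)C1 | intermediate
13 | (2R)-1-(3-ethoxy-5-hydroxyphenyl)propan-2-yl benzoate | CCOc1cc(O)cc(C[C@@H](C)OC(=O)c2ccccc2)c1 | intermediate
14 | (2R)-1-(3,5-dihydroxyphenyl)propan-2-yl benzoate | Oc1cc(O)cc(C[C@@H](C)OC(=O)c2ccccc2)c1 | intermediate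
15 | benzyl bromide | BrCc1ccccc1 | starting material
16 | (2R)-1-[3,5-bis(benzyloxy)phenyl]propan-2-yl benzoate | C[C@H](Cc1cc(OCc2ccccc2)cc(OCc2ccccc2)c1)OC(=O)c1ccccc1 | intermediate
17 | (2R)-1-[3,5-bis(benzyloxy)phenyl]propan-2-ol | C[C@H](Cc1cc(OCc2ccccc2)cc(OCc2ccccc2)c1)O | intermediate
18 | methyl (R)-3-hydroxybutanoate | COC(=O)C[C@@H](C)O | starting material
19 | benzyl 2,2,2-trichloroacetimidate | N=C(OCc1ccccc1)C(Cl)(Cl)Cl | starting material
20 | methyl (3R)-3-(benzyloxy)butanoate | COC(=O)C[C@@H](C)OCc1ccccc1 | intermediate
21 | (3R)-3-(benzyloxy)butanoic acid | OC(=O)C[C@@H](C)OCc1ccccc1 | intermediate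
22 | (2R)-1-[3,5-bis(benzyloxy)phenyl]propan-2-yl (3R)-3-(benzyloxy)butanoate | C[C@H](Cc1cc(OCc2ccccc2)cc(OCc2ccccc2)c1)OC(=O)C[C@@H](C)OCc1ccccc1 | intermediate
23 | (2R)-1-[3,5-bis(benzyloxy)-2-formylphenyl]propan-2-yl (3R)-3-(benzyloxy)butanoate | C[C@H](Cc1cc(OCc2ccccc2)cc(OCc2ccccc2)c1C=O)OC(=O)C[C@@H](C)OCc1ccccc1 | intermediate
24 | 2,4-bis(benzyloxy)-6-[(2R)-2-{[(3R)-3-(benzyloxy)butanoyl]oxy}propyl]benzoic acid | C[C@H](Cc1cc(OCc2ccccc2)cc(OCc2ccccc2)c1C(O)=O)OC(=O)C[C@@H](C)OCc1ccccc1 | intermediate
25 | ethyl (S)-3-hydroxybutanoate | CCOC(=O)C[C@H](C)O | starting material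
26 | prop-2-en-1-ol (allyl alcohol) | C=CCO | starting material
27 | prop-2-en-1-yl (3S)-3-hydroxybutanoate | C=CCOC(=O)C[C@H](C)O | intermediate
28 | prop-2-en-1-yl (3R)-3-({2,4-bis(benzyloxy)-6-[(2R)-2-{[(3R)-3-(benzyloxy)butanoyl]oxy}propyl]benzoyl}oxy)butanoate | C=CCOC(=O)C[C@@H](C)OC(=O)c1c(OCc2ccccc2)cc(OCc2ccccc2)cc1C[C@@H](C)OC(=O)C[C@@H](C)OCc1ccccc1 | intermediate
29 | (3R)-3-({2,4-bis(benzyloxy)-6-[(2R)-2-{[(3R)-3-(benzyloxy)butanoyl]oxy}propyl]benzoyl}oxy)butanoic acid | OC(=O)C[C@@H](C)OC(=O)c1c(OCc2ccccc2)cc(OCc2ccccc2)cc1C[C@@H](C)OC(=O)C[C@@H](C)OCc1ccccc1 | intermediate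
30 | (2R)-1-[3,5-bis(benzyloxy)phenyl]propan-2-yl (3R)-3-({2,4-bis(benzyloxy)-6-[(2R)-2-{[(3R)-3-(benzyloxy)butanoyl]oxy}propyl]benzoyl}oxy)butanoate | C[C@H](Cc1cc(OCc2ccccc2)cc(OCc2ccccc2)c1)OC(=O)C[C@@H](C)OC(=O)c1c(OCc2ccccc2)cc(OCc2ccccc2)cc1C[C@@H](C)OC(=O)C[C@@H](C)OCc1ccccc1 | intermediate
31 | Hansforester J, (2R)-1-(3,5-dihydroxyphenyl)propan-2-yl (3R)-3-({2,4-dihydroxy-6-[(2R)-2-{[(3R)-3-hydroxybutanoyl]oxy}propyl]benzoyl}oxy)butanoate | C[C@H](Cc1cc(O)cc(O)c1)OC(=O)C[C@@H](C)OC(=O)c1c(O)cc(O)cc1C[C@@H](C)OC(=O)C[C@@H](C)O | target

## Step count and least certain steps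

Total: 17 steps. Longest linear sequence: 14 steps (steps 1–7, 10–12 and 14–17). Steps 8 and 9 (acid 21) and step 13 (ester 27) are side branches. Alcohol 17 is needed twice, in step 10 and in step 16, so steps 1–7 are run on a scale that supplies both.

**Step 4 (key step).** The vinylketene 9 may be intercepted by the phenol that the reaction itself produces, and 9 may also dimerise, if the cycloaddition with the volatile ynol ether is slow. Ring opening of 10 may also stall at 80 °C. Raising the temperature to push it risks thermal loss of ethylene from the ynol ether. The fallback abandons ring construction and takes ring A from an aryl halide. It sets out from benzyl bromide 15, two equivalents of which O-benzylate commercial 5-bromobenzene-1,3-diol (K2CO3, DMF) to 1,3-bis(benzyloxy)-5-bromobenzene F1. Magnesium in THF converts this into [3,5-bis(benzyloxy)phenyl]magnesium bromide F2, which opens (R)-2-methyloxirane A5 at its CH2 carbon under CuI catalysis. The stereocentre is not touched, and the route is rejoined at 17.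

**Step 5.** Bromide may attack the secondary carbinol carbon once the benzoate carbonyl is bound to boron, with loss of configuration, or the benzoate may be cleaved. The ethyl ether is also cleaved more slowly than a methyl ether, which tempts longer and warmer reaction. The fallback changes the ether so that a weaker Lewis acid suffices. It sets out from 7. Propan-2-ol, KH and trichloroethylene give 2-[(1,2-dichloroethenyl)oxy]propane F3, and n-BuLi followed by a proton quench gives 2-(ethynyloxy)propane F4. Benzannulation of 7 with this ynol ether under the conditions of step 4 gives (2R)-1-[3-hydroxy-5-(propan-2-yloxy)phenyl]propan-2-yl benzoate F5. Its secondary alkyl ether is removed by BCl3 in CH2Cl2 at −78 → 0 °C, conditions that leave a benzoate alone, and the route is rejoined at 14.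

**Step 11.** Attack at the carbon between the two benzyloxy groups would give the wrong regioisomer. Acid set free during formylation may also remove the benzyl group that ends up ortho to the formyl group. The fallback replaces formylation and oxidation by halogenation and carbonylation. It sets out from 22. NIS with catalytic TFA in MeCN gives (2R)-1-[3,5-bis(benzyloxy)-2-iodophenyl]propan-2-yl (3R)-3-(benzyloxy)butanoate F6, with the strongly para-directing iodination going ortho to the chain. Palladium-catalysed hydroxycarbonylation (Pd2(dba)3, HCO2Li, Ac2O, i-Pr2NEt, LiCl, DMF, 80 °C) then gives the acid directly, and the route is rejoined at 24 without step 12.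

**Step 14.** The activated alcohol 27 has acidic α-hydrogens and may eliminate to the crotonate before the hindered carboxylate can displace the oxyphosphonium group. The fallback masks the unit B carboxyl as an alkene, which cannot eliminate. It sets out from 24. A Mitsunobu reaction with commercial (S)-pent-4-en-2-ol (PPh3, DIAD) gives, with inversion, (2R)-pent-4-en-2-yl 2,4-bis(benzyloxy)-6-[(2R)-2-{[(3R)-3-(benzyloxy)butanoyl]oxy}propyl]benzoate F7. Cleavage of the terminal alkene (OsO4 cat., NaIO4, 2,6-lutidine, dioxane/H2O) gives (2R)-4-oxobutan-2-yl 2,4-bis(benzyloxy)-6-[(2R)-2-{[(3R)-3-(benzyloxy)butanoyl]oxy}propyl]benzoate F8. Chlorite oxidation as in step 12 then rejoins the route at 29, without steps 13 and 15.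

**Step 16.** Activation of 29 acidifies the position α to the carbonyl, and loss of the β-aroyloxy group by E1cB elimination may compete with acylation of the secondary alcohol; rearrangement of the activated acid to an unreactive N-acylurea is a second drain. The fallback forms this ester bond before a β-leaving group is present. It sets out from 17. Heating with 2,2,6-trimethyl-4H-1,3-dioxin-4-one in toluene gives (2R)-1-[3,5-bis(benzyloxy)phenyl]propan-2-yl 3-oxobutanoate F9. Asymmetric hydrogenation of the ketone (H2, RuCl2[(S)-BINAP], EtOH/CH2Cl2), with the catalyst controlling the new centre, gives (2R)-1-[3,5-bis(benzyloxy)phenyl]propan-2-yl (3S)-3-hydroxybutanoate F10. A Mitsunobu reaction of this alcohol with acid 24, with inversion, rejoins the route at 30, without steps 13–15.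

## Further compounds

F1 | step 4 | 1,3-bis(benzyloxy)-5-bromobenzene | Brc1cc(OCc2ccccc2)cc(OCc2ccccc2)c1
F2 | step 4 | [3,5-bis(benzyloxy)phenyl]magnesium bromide | Br[Mg]c1cc(OCc2ccccc2)cc(OCc2ccccc2)c1
F3 | step 5 | 2-[(1,2-dichloroethenyl)oxy]propane | CC(C)OC(Cl)=CCl
F4 | step 5 | 2-(ethynyloxy)propane | CC(C)OC#C
F5 | step 5 | (2R)-1-[3-hydroxy-5-(propan-2-yloxy)phenyl]propan-2-yl benzoate | CC(C)Oc1cc(O)cc(C[C@@H](C)OC(=O)c2ccccc2)c1
F6 | step 11 | (2R)-1-[3,5-bis(benzyloxy)-2-iodophenyl]propan-2-yl (3R)-3-(benzyloxy)butanoate | C[C@H](Cc1cc(OCc2ccccc2)cc(OCc2ccccc2)c1I)OC(=O)C[C@@H](C)OCc1ccccc1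
F7 | step 14 | (2R)-pent-4-en-2-yl 2,4-bis(benzyloxy)-6-[(2R)-2-{[(3R)-3-(benzyloxy)butanoyl]oxy}propyl]benzoate | C=CC[C@@H](C)OC(=O)c1c(OCc2ccccc2)cc(OCc2ccccc2)cc1C[C@@H](C)OC(=O)C[C@@H](C)OCc1ccccc1
F8 | step 14 | (2R)-4-oxobutan-2-yl 2,4-bis(benzyloxy)-6-[(2R)-2-{[(3R)-3-(benzyloxy)butanoyl]oxy}propyl]benzoate | O=CC[C@@H](C)OC(=O)c1c(OCc2ccccc2)cc(OCc2ccccc2)cc1C[C@@H](C)OC(=O)C[C@@H](C)OCc1ccccc1
F9 | step 16 | (2R)-1-[3,5-bis(benzyloxy)phenyl]propan-2-yl 3-oxobutanoate | C[C@H](Cc1cc(OCc2ccccc2)cc(OCc2ccccc2)c1)OC(=O)CC(C)=O
F10 | step 16 | (2R)-1-[3,5-bis(benzyloxy)phenyl]propan-2-yl (3S)-3-hydroxybutanoate | C[C@H](Cc1cc(OCc2ccccc2)cc(OCc2ccccc2)c1)OC(=O)C[C@H](C)O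
A1 | alternative 1 | pentakis(benzyl carbonate) of Hansforester J | C[C@H](Cc1cc(OC(=O)OCc2ccccc2)cc(OC(=O)OCc2ccccc2)c1)OC(=O)C[C@@H](C)OC(=O)c1c(OC(=O)OCc2ccccc2)cc(OC(=O)OCc2ccccc2)cc1C[C@@H](C)OC(=O)C[C@@H](C)OC(=O)OCc1ccccc1
A2 | alternative 1 | bis-ketone precursor of A1, in which each arylpropan-2-yl carbon is bonded directly to the carbonyl carbon (two α-methyl ketones) | C[C@H](Cc1cc(OC(=O)OCc2ccccc2)cc(OC(=O)OCc2ccccc2)c1)C(=O)C[C@@H](C)OC(=O)c1c(OC(=O)OCc2ccccc2)cc(OC(=O)OCc2ccccc2)cc1C[C@@H](C)C(=O)C[C@@H](C)OC(=O)OCc1ccccc1
A3 | alternative 2 | (R)-6,8-bis(benzyloxy)-3-methylisochroman-1-one | C[C@@H]1Cc2cc(OCc3ccccc3)cc(OCc3ccccc3)c2C(=O)O1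
A4 | alternative 2 | 2,4-bis(benzyloxy)benzoic acid | OC(=O)c1ccc(OCc2ccccc2)cc1OCc1ccccc1
A5 | alternative 2 | (R)-2-methyloxirane | C[C@@H]1CO1
A6 | alternative 3 | (R)-1-[3,5-bis(benzyloxy)phenyl]propan-2-yl (R)-3-hydroxybutanoate | C[C@H](Cc1cc(OCc2ccccc2)cc(OCc2ccccc2)c1)OC(=O)C[C@@H](C)O
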